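**Retrosynthetic overview**
- The two esters go on last: tiglate on the allylic C8–OH, then hydroxyl-directed anti reduction of the C4 ketone, then the 4-(silyloxy)benzoate and desilylation.
- The hydroazulene keto-diol comes from SmI2 opening of the C–O bond α to the ketone in an 11-oxatricyclic ketol; the oxygen bridge is the future C8 oxygen and fixes its configuration.
- Key disconnection: the cyclopentanol ring is cut at C8a–C1 and C3–C3a. A β-keto radical from 1-isopropylcyclopropanol adds to the enone of an 8-oxabicyclo[3.2.1]octadienone on the bridge face, and the resulting enolate closes by aldol. This sets the quaternary carbon and two more stereocentres in one step.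
- The oxabicyclic dienone comes from an enantioselective oxidopyrylium [5+2] cycloaddition (pyranone from 3-methylfuran and CH2O by Achmatowicz rearrangement) with (E)-methyl propenyl sulfide, then sulfoxide elimination.
- Ring order: seven-membered ring first (as the oxygen-bridged bicycle), five-membered ring second (radical step), oxygen bridge opened last.

Assumption: the amine–thiourea of step 3 is whichever enantiomer gives the (1R,5R) adduct, the propenyl sulfide is used as the pure E isomer, and azulene locants of the target are used for all hydroazulenes.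

**Route**

Step 1
Reactants: 1 3-methylfuran; 2 formaldehyde (as paraformaldehyde)
Product: 4 (4-methylfuran-2-yl)methanol, via furyllithium 3 (not isolated)
Conditions: s-BuLi, TMEDA, THF, −78 to −20 °C; (CH2O)n, −20 °C to rt; H2O
Reagents that add atoms: none
Why: Furan α-lithiation with a bulky base goes mainly to the free α-position remote from the methyl group, and the furyllithium adds to formaldehyde (hydroxymethylation), the minor regioisomer being removed by distillation; no stereocentre is formed.

Step 2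
Reactants: 4 (4-methylfuran-2-yl)methanol
Product: 6 rac-3-methyl-5-oxo-5,6-dihydro-2H-pyran-2-yl benzoate, via hydroxypyranone 5 (not isolated)
Conditions: mCPBA, CH2Cl2, 0 °C; then BzCl, pyridine, DMAP (cat.), −20 °C
Reagents that add atoms: mCPBA (3-chloroperoxybenzoic acid), OOC(=O)c1cccc(Cl)c1; benzoyl chloride, O=C(Cl)c1ccccc1
Why: Achmatowicz oxidative ring expansion of the furfuryl alcohol followed by O-acylation of the lactol; the acetal stereocentre is racemic and is erased in step 3.

Step 3
Reactants: 6 rac-3-methyl-5-oxo-5,6-dihydro-2H-pyran-2-yl benzoate; 7 (E)-1-(methylsulfanyl)prop-1-ene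
Product: 9 (1R,5R,6R,7S)-4,7-dimethyl-6-(methylsulfanyl)-8-oxabicyclo[3.2.1]oct-3-en-2-one, via oxidopyrylium 8 (not isolated)
Conditions: 1-(trans-2-aminocyclohexyl)-3-[3,5-bis(trifluoromethyl)phenyl]thiourea (20 mol %, the enantiomer that gives the drawn configuration), 1,3-bis[3,5-bis(trifluoromethyl)phenyl]thiourea (20 mol %), AcOH (20 mol %), 7 (5 equiv), toluene, 40 °C
Reagents that add atoms: none
Why: Proposed new method: the primary amine condenses with the ketone of 6 while the thioureas abstract benzoate, so ylide 8 reacts as a chiral aminopyrylium whose open face takes up the electron-rich alkene in a suprafacial [5+2] cycloaddition (the sulfur-bearing carbon bonds to the ylide terminus remote from the oxide, giving the 6-sulfanyl-7-methyl regiochemistry, bridgeheads 1R,5R, and 6,7-trans from the E alkene); the closest known reaction type is the amine–thiourea-catalysed enantioselective intermolecular oxidopyrylium [5+2] cycloaddition with vinyl ethers.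

Step 4
Reactants: 9 (1R,5R,6R,7S)-4,7-dimethyl-6-(methylsulfanyl)-8-oxabicyclo[3.2.1]oct-3-en-2-one
Product: 11 (1R,5S)-4,7-dimethyl-8-oxabicyclo[3.2.1]octa-3,6-dien-2-one, via sulfoxide 10 (not isolated)
Conditions: mCPBA (1.0 equiv), CH2Cl2, −78 °C; then xylenes, 140 °C
Reagents that add atoms: none
Why: Chemoselective sulfide oxidation followed by thermal syn-elimination of the sulfoxide (sulfoxide pyrolysis), which can only take the cis hydrogen at C7 because the bridgehead hydrogen would give an anti-Bredt alkene; the bridgehead stereocentres are untouched and the C6/C7 centres disappear (the 6-exo,7-endo diastereomer of 9 converges to the same dienone).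

Step 5
Reactants: 12 methyl 2-methylpropanoate; 13 ethylmagnesium bromide
Product: 14 1-(propan-2-yl)cyclopropan-1-ol
Conditions: EtMgBr (2.2 equiv), Ti(OiPr)4 (20 mol %), Et2O, 0 °C to rt; H2O
Reagents that add atoms: none
Why: Kulinkovich cyclopropanation, in which the titanacyclopropane formed from two equivalents of EtMgBr and the titanium alkoxide adds twice to the ester carbonyl to give the tertiary cyclopropanol; no stereocentre.

Step 6 (key step)
Reactants: 11 (1R,5S)-4,7-dimethyl-8-oxabicyclo[3.2.1]octa-3,6-dien-2-one; 14 1-(propan-2-yl)cyclopropan-1-ol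
Product: 16 (1S,2R,5R,6R,8R)-5-hydroxy-2,9-dimethyl-5-(propan-2-yl)-11-oxatricyclo[6.2.1.0(2,6)]undec-9-en-7-one, via enolate 15 (not isolated)
Conditions: [Ir(dF(CF3)ppy)2(dtbbpy)]PF6 (2 mol %), K2HPO4 (1 equiv), 14 (1.5 equiv), MeCN, 450 nm LEDs, rt
Reagents that add atoms: none
Why: Proposed new method: photo-oxidation of 14 by the excited trivalent iridium complex with proton loss to phosphate and strain-driven ring opening gives the primary β-keto radical, which adds (Giese addition) to the enone β-carbon C4 of 11 on the exo face next to the oxygen bridge and so makes the quaternary centre syn to the bridge oxygen, the divalent iridium species then reduces the α-keto radical to enolate 15 (radical–polar crossover), and its intramolecular aldol addition to the isopropyl ketone closes the ring cis on the same face with the new hydroxyl syn to the ring ketone through a chelated transition state; the closest known reaction types are photoredox ring-opening Giese additions of cyclopropanols and radical–polar crossover Giese/aldol annulations.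

Step 7
Reactants: 16 (1S,2R,5R,6R,8R)-5-hydroxy-2,9-dimethyl-5-(propan-2-yl)-11-oxatricyclo[6.2.1.0(2,6)]undec-9-en-7-one
Product: 17 (3R,3aR,8S,8aR)-3,8-dihydroxy-6,8a-dimethyl-3-(propan-2-yl)-2,3,3a,5,8,8a-hexahydroazulen-4(1H)-one
Conditions: SmI2 (2.2 equiv), MeOH (4 equiv), THF, −78 °C
Reagents that add atoms: none
Why: Reductive cleavage of an α-alkoxy ketone by SmI2, in which the ketyl expels the α-oxygen, opens the bridge and leaves the alkoxide on C8 with its configuration unchanged, while kinetic α-protonation of the samarium dienolate keeps the C6=C7 alkene out of conjugation.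

Step 8
Reactants: 17 (3R,3aR,8S,8aR)-3,8-dihydroxy-6,8a-dimethyl-3-(propan-2-yl)-2,3,3a,5,8,8a-hexahydroazulen-4(1H)-one; 18 (2E)-2-methylbut-2-enoyl chloride
Product: 19 (3R,3aR,8S,8aR)-3-hydroxy-6,8a-dimethyl-4-oxo-3-(propan-2-yl)-1,2,3,3a,4,5,8,8a-octahydroazulen-8-yl (2E)-2-methylbut-2-enoate
Conditions: pyridine, DMAP (0.2 equiv), CH2Cl2, 0 °C to rt
Reagents that add atoms: none
Why: DMAP-catalysed acylation (acyl chloride esterification) of the only secondary alcohol, the tertiary alcohol being too hindered to react; no stereocentre is touched.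

Step 9
Reactants: 19 (3R,3aR,8S,8aR)-3-hydroxy-6,8a-dimethyl-4-oxo-3-(propan-2-yl)-1,2,3,3a,4,5,8,8a-octahydroazulen-8-yl (2E)-2-methylbut-2-enoate
Product: 20 (3R,3aS,4S,8S,8aR)-3,4-dihydroxy-6,8a-dimethyl-3-(propan-2-yl)-1,2,3,3a,4,5,8,8a-octahydroazulen-8-yl (2E)-2-methylbut-2-enoate
Conditions: Me4NBH(OAc)3, AcOH/MeCN (1:1), −30 °C
Reagents that add atoms: none
Why: Evans–Saksena reduction, in which the borohydride exchanges an acetate for the C3 hydroxyl and delivers hydride intramolecularly to the ketone face on which that oxygen sits, giving the 1,3-anti diol with 4S configuration.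

Step 10
Reactants: 21 4-bromophenol
Product: 22 (4-bromophenoxy)(tert-butyl)dimethylsilane
Conditions: TBSCl, imidazole, DMF, rt
Reagents that add atoms: TBSCl (tert-butyl(chloro)dimethylsilane), CC(C)(C)[Si](C)(C)Cl
Why: Imidazole-promoted silyl ether formation masks the acidic phenol for the lithiation and the later esterification.

Step 11
Reactants: 22 (4-bromophenoxy)(tert-butyl)dimethylsilane; 23 carbon dioxide
Product: 25 4-[(tert-butyldimethylsilyl)oxy]benzoic acid, via aryllithium 24 (not isolated)
Conditions: n-BuLi, THF, −78 °C; CO2 (g); aq. HCl to pH 3, 0 °C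
Reagents that add atoms: none
Why: Bromine–lithium exchange followed by carboxylation of the aryllithium gives the benzoic acid, and the aryl silyl ether survives the cold, mildly acidic work-up.

Step 12
Reactants: 20 (3R,3aS,4S,8S,8aR)-3,4-dihydroxy-6,8a-dimethyl-3-(propan-2-yl)-1,2,3,3a,4,5,8,8a-octahydroazulen-8-yl (2E)-2-methylbut-2-enoate; 25 4-[(tert-butyldimethylsilyl)oxy]benzoic acid
Product: 26 (3R,3aS,4S,8S,8aR)-3-hydroxy-6,8a-dimethyl-8-{[(2E)-2-methylbut-2-enoyl]oxy}-3-(propan-2-yl)-1,2,3,3a,4,5,8,8a-octahydroazulen-4-yl 4-[(tert-butyldimethylsilyl)oxy]benzoate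
Conditions: DCC, DMAP (0.3 equiv), CH2Cl2, 0 °C to rt
Reagents that add atoms: none
Why: Steglich esterification of the only secondary alcohol with retention at C4; the tertiary alcohol does not react.

Step 13
Reactants: 26 (3R,3aS,4S,8S,8aR)-3-hydroxy-6,8a-dimethyl-8-{[(2E)-2-methylbut-2-enoyl]oxy}-3-(propan-2-yl)-1,2,3,3a,4,5,8,8a-octahydroazulen-4-yl 4-[(tert-butyldimethylsilyl)oxy]benzoate
Product: 27 (3R,3aS,4S,8S,8aR)-3-hydroxy-6,8a-dimethyl-8-{[(2E)-2-methylbut-2-enoyl]oxy}-3-(propan-2-yl)-1,2,3,3a,4,5,8,8a-octahydroazulen-4-yl 4-hydroxybenzoate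
Conditions: TBAF (1.1 equiv), AcOH (1.2 equiv), THF, 0 °C
Reagents that add atoms: none
Why: Fluoride cleavage of the aryl silyl ether (desilylation), buffered with AcOH so that the phenoxide does not attack the two esters; no stereocentre is touched.

**Compound list**
1 | 3-methylfuran | Cc1ccoc1 | starting material
2 | formaldehyde (paraformaldehyde) | C=O | starting material
3 | (4-methylfuran-2-yl)lithium | [Li]c1cc(C)co1 | intermediate
4 | (4-methylfuran-2-yl)methanol | OCc1cc(C)co1 | intermediate
5 | rac-6-hydroxy-5-methyl-2H-pyran-3(6H)-one | O=C1COC(O)C(C)=C1 | intermediate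
6 | rac-3-methyl-5-oxo-5,6-dihydro-2H-pyran-2-yl benzoate | O=C1COC(OC(=O)c2ccccc2)C(C)=C1 | intermediate
7 | (E)-1-(methylsulfanyl)prop-1-ene | C/C=C/SC | starting material
8 | 5-methylpyrylium-3-olate | Cc1c[o+]cc([O-])c1 | intermediate
9 | (1R,5R,6R,7S)-4,7-dimethyl-6-(methylsulfanyl)-8-oxabicyclo[3.2.1]oct-3-en-2-one | O1[C@H]2[C@H](SC)[C@@H](C)[C@@H]1C(=O)C=C2C | intermediate
10 | (1R,5R,6R,7S)-6-(methanesulfinyl)-4,7-dimethyl-8-oxabicyclo[3.2.1]oct-3-en-2-one (both epimers at sulfur) | O1[C@H]2[C@H](S(C)=O)[C@@H](C)[C@@H]1C(=O)C=C2C | intermediate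
11 | (1R,5S)-4,7-dimethyl-8-oxabicyclo[3.2.1]octa-3,6-dien-2-one | O1[C@H]2C=C(C)[C@@H]1C(=O)C=C2C | intermediate
12 | methyl 2-methylpropanoate | COC(=O)C(C)C | starting material
13 | ethylmagnesium bromide | CC[Mg]Br | starting material
14 | 1-(propan-2-yl)cyclopropan-1-ol | CC(C)C1(O)CC1 | intermediate
15 | (1R,4R,5S)-4,7-dimethyl-4-(4-methyl-3-oxopentyl)-8-oxabicyclo[3.2.1]octa-2,6-dien-2-olate | O1[C@H]2C=C(C)[C@@H]1C([O-])=C[C@@]2(C)CCC(=O)C(C)C | intermediate
16 | (1S,2R,5R,6R,8R)-5-hydroxy-2,9-dimethyl-5-(propan-2-yl)-11-oxatricyclo[6.2.1.0(2,6)]undec-9-en-7-one | O1[C@H]2C=C(C)[C@@H]1C(=O)[C@@H]3[C@@]2(C)CC[C@@]3(O)C(C)C | intermediate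
17 | (3R,3aR,8S,8aR)-3,8-dihydroxy-6,8a-dimethyl-3-(propan-2-yl)-2,3,3a,5,8,8a-hexahydroazulen-4(1H)-one | O[C@H]1C=C(C)CC(=O)[C@@H]2[C@@]1(C)CC[C@@]2(O)C(C)C | intermediate
18 | (2E)-2-methylbut-2-enoyl chloride | C/C=C(\C)C(Cl)=O | starting material
19 | (3R,3aR,8S,8aR)-3-hydroxy-6,8a-dimethyl-4-oxo-3-(propan-2-yl)-1,2,3,3a,4,5,8,8a-octahydroazulen-8-yl (2E)-2-methylbut-2-enoate | C/C=C(\C)C(=O)O[C@H]1C=C(C)CC(=O)[C@@H]2[C@@]1(C)CC[C@@]2(O)C(C)C | intermediate
20 | (3R,3aS,4S,8S,8aR)-3,4-dihydroxy-6,8a-dimethyl-3-(propan-2-yl)-1,2,3,3a,4,5,8,8a-octahydroazulen-8-yl (2E)-2-methylbut-2-enoate | C/C=C(\C)C(=O)O[C@H]1C=C(C)C[C@H](O)[C@@H]2[C@@]1(C)CC[C@@]2(O)C(C)C | intermediate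
21 | 4-bromophenol | Oc1ccc(Br)cc1 | starting material
22 | (4-bromophenoxy)(tert-butyl)dimethylsilane | CC(C)(C)[Si](C)(C)Oc1ccc(Br)cc1 | intermediate
23 | carbon dioxide | O=C=O | starting material
24 | {4-[(tert-butyldimethylsilyl)oxy]phenyl}lithium | [Li]c1ccc(O[Si](C)(C)C(C)(C)C)cc1 | intermediate
25 | 4-[(tert-butyldimethylsilyl)oxy]benzoic acid | CC(C)(C)[Si](C)(C)Oc1ccc(cc1)C(O)=O | intermediate
26 | (3R,3aS,4S,8S,8aR)-3-hydroxy-6,8a-dimethyl-8-{[(2E)-2-methylbut-2-enoyl]oxy}-3-(propan-2-yl)-1,2,3,3a,4,5,8,8a-octahydroazulen-4-yl 4-[(tert-butyldimethylsilyl)oxy]benzoate | C/C=C(\C)C(=O)O[C@H]1C=C(C)C[C@H](OC(=O)c2ccc(O[Si](C)(C)C(C)(C)C)cc2)[C@@H]2[C@@]1(C)CC[C@@]2(O)C(C)C | intermediate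
27 | (3R,3aS,4S,8S,8aR)-3-hydroxy-6,8a-dimethyl-8-{[(2E)-2-methylbut-2-enoyl]oxy}-3-(propan-2-yl)-1,2,3,3a,4,5,8,8a-octahydroazulen-4-yl 4-hydroxybenzoate | C/C=C(\C)C(=O)O[C@H]1C=C(C)C[C@H](OC(=O)c2ccc(O)cc2)[C@@H]2[C@@]1(C)CC[C@@]2(O)C(C)C | target

**Step count and risks**
Total step count: 13. Longest linear sequence: 10 steps (steps 1, 2, 3, 4, 6, 7, 8, 9, 12, 13).

The three steps most likely to fail:

Step 3 (catalytic asymmetric [5+2] with a vinyl sulfide; the substrate class, the regiochemistry and the ee are untested). The fallback replaces catalyst control by auxiliary control; it sets out from 6 and comes back at 11. (E)-1-Bromopropene and magnesium give (E)-prop-1-en-1-ylmagnesium bromide F1, which displaces menthoxide from (1R,2S,5R)-menthyl (S)-4-methylbenzenesulfinate with inversion at sulfur (Andersen synthesis) to give (R)-1-methyl-4-[(E)-prop-1-ene-1-sulfinyl]benzene F2. The ylide made from 6 with Et3N in toluene adds to this electron-poor alkene with the same regiochemistry under the facial control of the sulfinyl group, giving (1R,5R,6R,7S)-4,7-dimethyl-6-[(R)-4-methylbenzenesulfinyl]-8-oxabicyclo[3.2.1]oct-3-en-2-one F3. After removal of the minor diastereomer, F3 loses the sulfenic acid at 110 °C and gives 11 directly. If the other facial sense prevails, the enantiomeric sulfinate is used.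

Step 6 (intermolecular radical addition to a β,β-disubstituted enone carbon and the enolate crossover into the aldol). The fallback keeps the radical C–C bond formation but separates it from the ring closure; it sets out from 11 and 14 and comes back at 16. Ring-opening bromination of 14 with NBS gives 1-bromo-4-methylpentan-3-one F4. Slow addition of (TMS)3SiH and AIBN to F4 and 11 in benzene at 80 °C gives, by a tin-free reductive Giese addition on the same exo face, the isolated diketone (1R,4R,5S)-4,7-dimethyl-4-(4-methyl-3-oxopentyl)-8-oxabicyclo[3.2.1]oct-6-en-2-one F5. The ring ketone of F5 can only enolise towards C3 because the other α-carbon is a bridgehead, so a reversible aldol with catalytic KOtBu in THF/tBuOH at 0 °C closes the cis-fused cyclopentanol and gives 16.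

Step 9 (anti-selective directed reduction with a tertiary hydroxyl as the directing group in a seven-membered ring). The fallback makes the other epimer on purpose and inverts it during the esterification; it sets out from 19 and comes back at 26. Chelation-controlled syn reduction (Et2BOMe, NaBH4, THF/MeOH, −78 °C) gives (3R,3aS,4R,8S,8aR)-3,4-dihydroxy-6,8a-dimethyl-3-(propan-2-yl)-1,2,3,3a,4,5,8,8a-octahydroazulen-8-yl (2E)-2-methylbut-2-enoate F6. A Mitsunobu esterification of F6 with acid 25 (PPh3, DIAD, toluene, 0 °C) inverts C4 and gives 26, so steps 9 and 12 are both replaced.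

Further compounds
F1 | step 3 | (E)-prop-1-en-1-ylmagnesium bromide | C/C=C/[Mg]Br
F2 | step 3 | (R)-1-methyl-4-[(E)-prop-1-ene-1-sulfinyl]benzene | C/C=C/[S@@](=O)c1ccc(C)cc1
F3 | step 3 | (1R,5R,6R,7S)-4,7-dimethyl-6-[(R)-4-methylbenzenesulfinyl]-8-oxabicyclo[3.2.1]oct-3-en-2-one | O1[C@H]2[C@H]([S@@](=O)c3ccc(C)cc3)[C@@H](C)[C@@H]1C(=O)C=C2C
F4 | step 6 | 1-bromo-4-methylpentan-3-one | BrCCC(=O)C(C)C
F5 | step 6 | (1R,4R,5S)-4,7-dimethyl-4-(4-methyl-3-oxopentyl)-8-oxabicyclo[3.2.1]oct-6-en-2-one | O1[C@H]2C=C(C)[C@@H]1C(=O)C[C@@]2(C)CCC(=O)C(C)C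
F6 | step 9 | (3R,3aS,4R,8S,8aR)-3,4-dihydroxy-6,8a-dimethyl-3-(propan-2-yl)-1,2,3,3a,4,5,8,8a-octahydroazulen-8-yl (2E)-2-methylbut-2-enoate | C/C=C(\C)C(=O)O[C@H]1C=C(C)C[C@@H](O)[C@@H]2[C@@]1(C)CC[C@@]2(O)C(C)C
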